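| flask | J | E | X | remark | time |
|---|---|---|---|---|---|
| dusk | 0.50 M | 0.28 M | 0.050 M | run made earlier |  |
| spring | 0.50 M | 0.77 M | 0.050 M | run made earlier |  |
| noon | 0.54 M | 0.40 M | 0.050 M | run made earlier |  |
| east | 0.50 M | 0.400 M | 0.0500 M |  | 30 h |
| north | 0.25 M | 0.250 M | 0.0120 M |  | 30 h |
| south-east | 0.15 M | 0.400 M | 0.0250 M |  | 30 h |
| west | 0.12 M | 0.600 M | 0.0120 M |  | 30 h |
| south | 2.0 M | 0.250 M | 0.0500 M |  | 30 h |

- dusk (time / h: D / %, J / %): 8.00: 15, 63; 15.0: 16, 59; 25.0: 19, 56; 30.0: 21, 53
- spring (time / h: D / %, J / %): 4.00: 35, 43; 10.0: 54, 27; 20.0: 64, 21; 30.0: 67, 16
- noon (time / h: D / %, J / %): 2.50: 12, 75; 6.00: 19, 60; 12.0: 26, 49; 30.0: 26, 45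

(each reading ± 1.5 percentage points)

* the flasks by amount of D, in percent of the J charged, highest first, at 30 h (east / north / south-east / west / south)
* the same order at 6.0 h (east / north / south-east / west / south)
* the amount of D, in percent of the J charged of the flask you put first, at 30 h
* the amount of D, in percent of the J charged of the flask you put last, at 30 h

- no earlier run changes the charge of X; that part of a forecast is a guess

- The ratio of J lost plus D formed to E charged reads 1.09 at the last reading of the noon run, near one, with D reading 26% at 12.0 h and 26% at 30.0 h. This is read as one E for each J lost and a second E for each D.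
- In west, the E charged over twice the J charged is 2.50. This ratio, the ceiling, is, up to one, the fraction of the J charged that E can pay for as D. Above one, J is the limiting reagent instead of E.
- The ceiling is lower in south-east (1.33) than in west, lower again in north (0.500), then east (0.400) and south (0.0625). That is the order reckoned here for 30 h, with south expected below its ceiling.
- The early end comes from the first noon reading. Taken as pseudo-first-order in J with E as charged, it reads as a rate constant of 0.288 L mol⁻¹ h⁻¹ for the first uptake of E by J.
- With E as charged, J in west halves in 4.02 h, much shorter than 30 h. D in west is therefore expected close to the whole J charged.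
- At 6.0 h the same constant ranks the uptake of J by E charged, so west is expected first. East and south-east share one E charge, but by this first uptake alone, with J as charged, E halves in 4.82 h in east and 16.1 h in south-east, so south-east is expected ahead of east. North, with less E charged than east, is expected behind east.
- In south, by the same uptake with J as charged, E halves in 1.20 h, shorter than 6.0 h, so south is expected last at that time too.
- No J is to be added, since with E held the ceiling falls as J rises: east stands below south-east on one E charge. X stays as charged, since its effect is a guess.
- The forecast gives south-east > west > east > north > south at 30 h and east > south-east > west > north > south at 6.0 h, with top 66% and low 2%, differing from the reckoning here in first place at both times: “South-east and west have excess E and are limited by time”.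
- The flasks give west > south-east > north > east > south at 30 h and west > south-east > east > north > south at 6.0 h, with top 96.5% and low 1.56%. West, with ceiling 2.50, holds J at 0.867% of the J charged and 61% of its own E at 30.0 h.

    J + L → Z (k = 0.0754 L mol⁻¹ h⁻¹)
    L + X → G (k = 0.598 L mol⁻¹ h⁻¹)
    J + E → L + Q (k = 0.383 L mol⁻¹ h⁻¹)
    E + L → D + Q (k = 1.23 L mol⁻¹ h⁻¹)

- A neighbour of west charged with 0.48 M of J has its ceiling at 0.625, and its D stands below that, at 53.8%, with 1.5% of its E left.

All runs are simulated on assumed constants, noise included.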